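**Retrosynthetic overview**

1. The C3 ester of 28 is made last by acylating diol 20 with dienoic acid 27 (from (R)-2-methylbutan-1-ol by Wittig and Horner–Wadsworth–Emmons reactions). The C11–C13 unit on C7 comes from acetone: aldol on the α-alkoxy enolate of dienone 12, dehydration, SeO2 oxidation, acetylation.
2. Dienone 12 comes from enone 10 by quinone dehydrogenation. The C3 and C4 stereocentres of 10 are set together by one hydroboration of the C3=C4 alkene 7.
3. Ring A (C1, C2, C3, C4, C5, C10) is never closed as a six-membered ring. It is grown from the five-membered ketone ring (C1, C2, C3, C5, C10) of the bought bicyclic dione 1 by a one-carbon ring enlargement: CH3CBr2Li adds to the ring carbonyl C3, the C3–C5 bond shifts to the new carbon C4, and the enolate is caught as the C3=C4 enol triflate 6.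
4. Enabling feature: the five-ring carbonyl carbon C3 lies between a CH2 (C2) and the quaternary ring-fusion carbon C5 that carries the angular methyl. The more substituted C5 should migrate with retention, the inserted C4 (with its methyl C15) lands between C3 and C5, and the enolate double bond is fixed at C3=C4. The ring B enone (C8=O, C9=C10) is masked as a dithiane meanwhile.
5. Ring order: ring B is present in 1 (chiral pool, C5 centre); ring A reaches its final size second (step 2); ring B oxidation and the two esters follow.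

Key step: step 2

Assumption: (7aR)-7a-methyl-2,3,7,7a-tetrahydro-1H-indene-1,5(6H)-dione (1) and (R)-2-methylbutan-1-ol (21) are taken as purchasable single enantiomers; C numbers in names are eremophilane numbers (ring A = C1–C5 and C10, ring B = C5–C10, methyl C14 on C5, methyl C15 on C4, side chain C11–C13 on C7).

**Route**

Step 1
Reactants: 1 (7aR)-7a-methyl-2,3,7,7a-tetrahydro-1H-indene-1,5(6H)-dione
Product: 2 (7a′R)-7a′-methyl-2′,3′,7′,7a′-tetrahydrospiro[1,3-dithiane-2,5′-inden]-1′(6′H)-one
Conditions: HS(CH2)3SH (1.05 equiv), BF3·OEt2 (cat.), AcOH/CH2Cl2, 0 °C → rt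
Reagents that add atoms: propane-1,3-dithiol, SCCCS
Why: Chemoselective thioketalisation should take the conjugated six-ring carbonyl because the five-ring ketone is neopentyl (next to the quaternary carbon), as in 4-ene-3,17-dione steroids; the C=C stays in place and no stereocentre is touched.

Step 2
Reactants: 2 (7a′R)-7a′-methyl-2′,3′,7′,7a′-tetrahydrospiro[1,3-dithiane-2,5′-inden]-1′(6′H)-one; 3 1,1-dibromoethane
Product: 6 (5R)-8,8-(propane-1,3-diyldithio)-11,12,13-trinoreremophila-3,9-dien-3-yl trifluoromethanesulfonate, via lithium alkoxide 4 (not isolated), via lithium enolate 5 (not isolated)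
Conditions: 3 (1.5 equiv), lithium 2,2,6,6-tetramethylpiperidide (1.5 equiv), THF, −95 °C; n-BuLi (2.0 equiv), −95 → −20 °C; PhNTf2 (2.5 equiv), −20 °C → rt
Reagents that add atoms: N-phenylbis(trifluoromethanesulfonimide), O=S(=O)(N(c1ccccc1)S(=O)(=O)C(F)(F)F)C(F)(F)F
Why: Mechanism: CH3CBr2Li (made in the flask from 3) adds to the only free carbonyl, C3, from the face away from the angular methyl to give alkoxide 4; Br/Li exchange with n-BuLi then makes a β-oxido carbenoid, and the ring bond C3–C5 shifts to the carbenoid carbon with loss of LiBr, which inserts that carbon as C4 (already bearing C15) between C3 and C5 and turns the five-membered ring (C1, C2, C3, C5, C10) into six-membered ring A as its lithium enolate 5, caught on oxygen by PhNTf2. The closest known reaction type is the β-oxido carbenoid one-carbon ring enlargement of cycloalkanones by dibromoalkyllithiums, whose primary product is likewise an enolate that can be trapped. No ring is closed from an open chain: ring A arises by a 1,2-alkyl shift (ring expansion from five to six atoms), and the migrating C5 keeps its configuration, so the quaternary centre of 1 is carried over intact. No new stereocentre is created (C3 and C4 are sp2 in 6); what the step fixes is the position of the double bond, C3=C4, which step 4 needs. The selectivity needed is migration of C5 and not of C2, and the substrate should secure it: the fully substituted C5 is the more electron-rich migrating carbon in this pinacol-like shift onto an electrophilic carbenoid carbon (more substituted α-carbons are expected to migrate preferentially in this reaction class), while the dithiane removes the second carbonyl from play.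

Step 3
Reactants: 6 (5R)-8,8-(propane-1,3-diyldithio)-11,12,13-trinoreremophila-3,9-dien-3-yl trifluoromethanesulfonate
Product: 7 (5S)-8,8-(propane-1,3-diyldithio)-11,12,13-trinoreremophila-3,9-diene
Conditions: Pd(OAc)2 (5 mol %), PPh3 (10 mol %), HCO2H, Et3N, DMF, 60 °C
Reagents that add atoms: none
Why: Palladium-catalysed formate reduction of an enol triflate (oxidative addition, decarboxylation of formate to hydride, reductive elimination) should replace OTf by H without moving the double bond; no stereocentre is involved.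

Step 4
Reactants: 7 (5S)-8,8-(propane-1,3-diyldithio)-11,12,13-trinoreremophila-3,9-diene
Product: 9 (3S,4S,5S)-8,8-(propane-1,3-diyldithio)-11,12,13-trinoreremophil-9-en-3-ol, via alkylborane 8 (not isolated)
Conditions: BH3·THF (1.1 equiv), THF, 0 °C → rt; then NaOH, H2O2, H2O, 0 °C
Reagents that add atoms: borane–tetrahydrofuran, B.C1CCOC1 (boron stays only in 8); hydrogen peroxide, OO
Why: Hydroboration–oxidation should put boron on the unhindered CH terminus C3 and hydrogen on C4, both from the ring A face opposite the axial C5 methyl, so one syn addition sets C4 (methyl cis to the C5 methyl) and C3 (hydroxyl trans to both methyls), as expected for 4-methyl-3-ene octalins with an angular methyl, while the C9=C10 alkene flanked by the quaternary C5 and the dithiane carbon should react far more slowly.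

Step 5
Reactants: 9 (3S,4S,5S)-8,8-(propane-1,3-diyldithio)-11,12,13-trinoreremophil-9-en-3-ol
Product: 10 (3S,4S,5S)-3-hydroxy-11,12,13-trinoreremophil-9-en-8-one
Conditions: PhI(O2CCF3)2 (1.5 equiv), MeCN/H2O 9:1, 0 °C
Reagents that add atoms: water, O
Why: Oxidative dethioketalisation with a trivalent iodine reagent should unmask the conjugated ketone quickly and leave the secondary alcohol and the three stereocentres untouched.

Step 6
Reactants: 10 (3S,4S,5S)-3-hydroxy-11,12,13-trinoreremophil-9-en-8-one
Product: 11 (3S,4S,5S)-3-(methoxymethoxy)-11,12,13-trinoreremophil-9-en-8-one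
Conditions: MeOCH2Cl (3 equiv), i-Pr2NEt (4 equiv), CH2Cl2, 0 °C → rt
Reagents that add atoms: chloromethyl methyl ether, COCCl
Why: Acetal protection (O-alkylation) of the C3 hydroxyl gives an ether that should survive the quinone, the amide bases and the oxidants of steps 7–13 and cannot migrate.

Step 7
Reactants: 11 (3S,4S,5S)-3-(methoxymethoxy)-11,12,13-trinoreremophil-9-en-8-one
Product: 12 (3S,4S,5S)-3-(methoxymethoxy)-11,12,13-trinoreremophila-1,9-dien-8-one
Conditions: chloranil (2 equiv), t-BuOH, reflux
Reagents that add atoms: none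
Why: Quinone dehydrogenation of a 4-en-3-one type enone through its extended dienol should remove hydride from C2 and give the linear 1,9-dien-8-one, C1 being the only γ position that carries hydrogen; C3, C4 and C5 are not involved.

Step 8
Reactants: 12 (3S,4S,5S)-3-(methoxymethoxy)-11,12,13-trinoreremophila-1,9-dien-8-one
Product: 13 (3S,4S,5S,7RS)-7-hydroxy-3-(methoxymethoxy)-11,12,13-trinoreremophila-1,9-dien-8-one
Conditions: LiN(i-Pr)2 (1.1 equiv), THF, −78 °C; then 2-(benzenesulfonyl)-3-phenyloxaziridine (1.3 equiv), −78 °C; aqueous work-up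
Reagents that add atoms: 2-(benzenesulfonyl)-3-phenyloxaziridine, O=S(=O)(c1ccccc1)N1OC1c1ccccc1
Why: Kinetic deprotonation of the dienone should take the α′ hydrogen at C7 and the cross-conjugated enolate is hydroxylated at carbon by the N-sulfonyloxaziridine (enolate oxidation); the C7 configuration formed here does not matter because C7 becomes planar again in step 10.

Step 9
Reactants: 13 (3S,4S,5S,7RS)-7-hydroxy-3-(methoxymethoxy)-11,12,13-trinoreremophila-1,9-dien-8-one
Product: 14 (3S,4S,5S,7RS)-3,7-bis(methoxymethoxy)-11,12,13-trinoreremophila-1,9-dien-8-one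
Conditions: MeOCH2Cl (3 equiv), i-Pr2NEt (4 equiv), CH2Cl2, 0 °C → rt
Reagents that add atoms: chloromethyl methyl ether, COCCl
Why: O-Alkylation of the secondary α-hydroxy ketone gives an acetal that, unlike a silyl ether, cannot shift to the enolate oxygen in step 10, so the enolate stays nucleophilic at C7.

Step 10
Reactants: 14 (3S,4S,5S,7RS)-3,7-bis(methoxymethoxy)-11,12,13-trinoreremophila-1,9-dien-8-one; 15 acetone
Product: 16 (3S,4S,5S,7S)-11-hydroxy-3,7-bis(methoxymethoxy)eremophila-1,9-dien-8-one
Conditions: LiN(i-Pr)2 (1.1 equiv), THF, −78 °C; then 15 (5 equiv), −78 °C; AcOH quench at −78 °C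
Reagents that add atoms: none
Why: Aldol addition of the fully substituted α-alkoxy enolate to acetone should occur from the ring B face opposite the axial C5 methyl (1,3 to C7), which puts the new carbon substituent trans and the C7 oxygen cis to that methyl as the target requires; the cold acid quench is meant to forestall retro-aldol.

Step 11
Reactants: 16 (3S,4S,5S,7S)-11-hydroxy-3,7-bis(methoxymethoxy)eremophila-1,9-dien-8-one
Product: 17 (3S,4S,5S,7S)-3,7-bis(methoxymethoxy)eremophila-1,9,11-trien-8-one
Conditions: methyl N-(triethylammoniosulfonyl)carbamate (2 equiv), toluene, 60 °C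
Reagents that add atoms: none
Why: Burgess dehydration (syn elimination of the sulfamate ester) can only take a methyl hydrogen because C7 is fully substituted, so the isopropenyl group should form without regiochemical choice.

Step 12
Reactants: 17 (3S,4S,5S,7S)-3,7-bis(methoxymethoxy)eremophila-1,9,11-trien-8-one
Product: 18 (3S,4S,5S,7S)-12-hydroxy-3,7-bis(methoxymethoxy)eremophila-1,9,11(13)-trien-8-one
Conditions: SeO2 (0.5 equiv), t-BuOOH (3 equiv), CH2Cl2, rt
Reagents that add atoms: selenium dioxide, O=[Se]=O; tert-butyl hydroperoxide, CC(C)(C)OO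
Why: Allylic oxidation with SeO2 (ene reaction then 2,3-sigmatropic shift) should hydroxylate the methyl of the 1,1-disubstituted alkene, the only electron-rich alkene with allylic hydrogens, while the electron-poor dienone does not react.

Step 13
Reactants: 18 (3S,4S,5S,7S)-12-hydroxy-3,7-bis(methoxymethoxy)eremophila-1,9,11(13)-trien-8-one
Product: 19 (3S,4S,5S,7S)-3,7-bis(methoxymethoxy)-8-oxoeremophila-1,9,11(13)-trien-12-yl acetate
Conditions: Ac2O (2 equiv), pyridine, DMAP (cat.), CH2Cl2, 0 °C
Reagents that add atoms: acetic anhydride, CC(=O)OC(C)=O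
Why: Acylation under nucleophilic catalysis of the only free hydroxyl (primary, allylic).

Step 14
Reactants: 19 (3S,4S,5S,7S)-3,7-bis(methoxymethoxy)-8-oxoeremophila-1,9,11(13)-trien-12-yl acetate
Product: 20 (3S,4S,5S,7S)-3,7-dihydroxy-8-oxoeremophila-1,9,11(13)-trien-12-yl acetate
Conditions: Me2BBr (5 equiv), CH2Cl2, −78 °C; then sat. aq. NaHCO3
Reagents that add atoms: none
Why: Lewis-acid cleavage of both methoxymethyl acetals by the bromoborane at low temperature should leave the allylic acetate, the dienone and the tertiary α-ketol intact.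

Step 15
Reactants: 21 (R)-2-methylbutan-1-ol; 22 2-(triphenylphosphoranylidene)propanal
Product: 24 (2E,4R)-2,4-dimethylhex-2-enal, via (R)-2-methylbutanal 23 (not isolated)
Conditions: TEMPO (10 mol %), PhI(OAc)2 (1.1 equiv), CH2Cl2, rt; then 22 (1.2 equiv), 40 °C
Reagents that add atoms: none
Why: Nitroxyl-catalysed oxidation gives the configurationally labile aldehyde under non-basic conditions and the stabilised ylide consumes it at once in an E-selective Wittig reaction; the stereocentre comes from the chiral pool.

Step 16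
Reactants: 24 (2E,4R)-2,4-dimethylhex-2-enal; 25 triethyl phosphonoacetate
Product: 26 ethyl (2E,4E,6R)-4,6-dimethylocta-2,4-dienoate
Conditions: 25 (1.3 equiv), NaH (1.2 equiv), THF, 0 °C → rt
Reagents that add atoms: none
Why: Horner–Wadsworth–Emmons olefination of the enal with the stabilised phosphonate anion should give the 2E alkene and leave the 4E alkene and the C6 centre untouched.

Step 17
Reactants: 26 ethyl (2E,4E,6R)-4,6-dimethylocta-2,4-dienoate
Product: 27 (2E,4E,6R)-4,6-dimethylocta-2,4-dienoic acid
Conditions: LiOH (3 equiv), THF/MeOH/H2O, rt; then 1 M HCl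
Reagents that add atoms: lithium hydroxide, [Li+].[OH-]
Why: Saponification of the ethyl ester; the stereocentre is remote from the carboxylate and should not epimerise.

Step 18
Reactants: 20 (3S,4S,5S,7S)-3,7-dihydroxy-8-oxoeremophila-1,9,11(13)-trien-12-yl acetate; 27 (2E,4E,6R)-4,6-dimethylocta-2,4-dienoic acid
Product: 28 (3S,4S,5S,7S)-12-acetoxy-7-hydroxy-8-oxoeremophila-1,9,11(13)-trien-3-yl (2E,4E,6R)-4,6-dimethylocta-2,4-dienoate
Conditions: 27 (1.5 equiv), N,N′-dicyclohexylcarbodiimide (1.6 equiv), DMAP (0.3 equiv), CH2Cl2, 0 °C → rt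
Reagents that add atoms: none
Why: Carbodiimide esterification (Steglich) should acylate the secondary allylic C3 hydroxyl with retention, the tertiary C7 hydroxyl being too hindered to compete.

**Compound list**

1 | (7aR)-7a-methyl-2,3,7,7a-tetrahydro-1H-indene-1,5(6H)-dione | C[C@@]12CCC(=O)C=C1CCC2=O | starting material
2 | (7a′R)-7a′-methyl-2′,3′,7′,7a′-tetrahydrospiro[1,3-dithiane-2,5′-inden]-1′(6′H)-one | C[C@@]12CCC3(SCCCS3)C=C1CCC2=O | intermediate
3 | 1,1-dibromoethane | CC(Br)Br | starting material
4 | lithium alkoxide of the 1,1-dibromoethyl carbinol formed at the five-ring carbonyl of 2 (new C–C bond trans to the angular methyl) | C[C@@]12CCC3(SCCCS3)C=C1CC[C@]2([O-])C(C)(Br)Br.[Li+] | intermediate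
5 | lithium (5R)-8,8-(propane-1,3-diyldithio)-11,12,13-trinoreremophila-3,9-dien-3-olate | C[C@@]12CCC3(SCCCS3)C=C1CCC([O-])=C2C.[Li+] | intermediate
6 | (5R)-8,8-(propane-1,3-diyldithio)-11,12,13-trinoreremophila-3,9-dien-3-yl trifluoromethanesulfonate | C[C@@]12CCC3(SCCCS3)C=C1CCC(OS(=O)(=O)C(F)(F)F)=C2C | intermediate
7 | (5S)-8,8-(propane-1,3-diyldithio)-11,12,13-trinoreremophila-3,9-diene | C[C@@]12CCC3(SCCCS3)C=C1CCC=C2C | intermediate
8 | 3-boranyl adduct of 7 (boron on C3 and new hydrogen on C4, both trans to the C5 methyl) | C1C[C@]2(C)C(=CC13SCCCS3)CC[C@H](B)[C@H]2C | intermediate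
9 | (3S,4S,5S)-8,8-(propane-1,3-diyldithio)-11,12,13-trinoreremophil-9-en-3-ol | C1C[C@]2(C)C(=CC13SCCCS3)CC[C@H](O)[C@H]2C | intermediate
10 | (3S,4S,5S)-3-hydroxy-11,12,13-trinoreremophil-9-en-8-one | C1C[C@]2(C)C(=CC1=O)CC[C@H](O)[C@H]2C | intermediate
11 | (3S,4S,5S)-3-(methoxymethoxy)-11,12,13-trinoreremophil-9-en-8-one | C1C[C@]2(C)C(=CC1=O)CC[C@H](OCOC)[C@H]2C | intermediate
12 | (3S,4S,5S)-3-(methoxymethoxy)-11,12,13-trinoreremophila-1,9-dien-8-one | C1C[C@]2(C)C(=CC1=O)C=C[C@H](OCOC)[C@H]2C | intermediate
13 | (3S,4S,5S,7RS)-7-hydroxy-3-(methoxymethoxy)-11,12,13-trinoreremophila-1,9-dien-8-one (C7 epimers) | OC1C[C@]2(C)C(=CC1=O)C=C[C@H](OCOC)[C@H]2C | intermediate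
14 | (3S,4S,5S,7RS)-3,7-bis(methoxymethoxy)-11,12,13-trinoreremophila-1,9-dien-8-one (C7 epimers) | COCOC1C[C@]2(C)C(=CC1=O)C=C[C@H](OCOC)[C@H]2C | intermediate
15 | acetone | CC(C)=O | starting material
16 | (3S,4S,5S,7S)-11-hydroxy-3,7-bis(methoxymethoxy)eremophila-1,9-dien-8-one | CC(C)(O)[C@@]1(OCOC)C[C@]2(C)C(=CC1=O)C=C[C@H](OCOC)[C@H]2C | intermediate
17 | (3S,4S,5S,7S)-3,7-bis(methoxymethoxy)eremophila-1,9,11-trien-8-one | C=C(C)[C@@]1(OCOC)C[C@]2(C)C(=CC1=O)C=C[C@H](OCOC)[C@H]2C | intermediate
18 | (3S,4S,5S,7S)-12-hydroxy-3,7-bis(methoxymethoxy)eremophila-1,9,11(13)-trien-8-one | C=C(CO)[C@@]1(OCOC)C[C@]2(C)C(=CC1=O)C=C[C@H](OCOC)[C@H]2C | intermediate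
19 | (3S,4S,5S,7S)-3,7-bis(methoxymethoxy)-8-oxoeremophila-1,9,11(13)-trien-12-yl acetate | C=C(COC(C)=O)[C@@]1(OCOC)C[C@]2(C)C(=CC1=O)C=C[C@H](OCOC)[C@H]2C | intermediate
20 | (3S,4S,5S,7S)-3,7-dihydroxy-8-oxoeremophila-1,9,11(13)-trien-12-yl acetate | C=C(COC(C)=O)[C@@]1(O)C[C@]2(C)C(=CC1=O)C=C[C@H](O)[C@H]2C | intermediate
21 | (R)-2-methylbutan-1-ol | OC[C@H](C)CC | starting material
22 | 2-(triphenylphosphoranylidene)propanal | CC(C=O)=P(c1ccccc1)(c1ccccc1)c1ccccc1 | starting material
23 | (R)-2-methylbutanal | O=C[C@H](C)CC | intermediate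
24 | (2E,4R)-2,4-dimethylhex-2-enal | O=C/C(C)=C/[C@H](C)CC | intermediate
25 | triethyl phosphonoacetate | CCOC(=O)CP(=O)(OCC)OCC | starting material
26 | ethyl (2E,4E,6R)-4,6-dimethylocta-2,4-dienoate | CCOC(=O)/C=C/C(C)=C/[C@H](C)CC | intermediate
27 | (2E,4E,6R)-4,6-dimethylocta-2,4-dienoic acid | OC(=O)/C=C/C(C)=C/[C@H](C)CC | intermediate
28 | (3S,4S,5S,7S)-12-acetoxy-7-hydroxy-8-oxoeremophila-1,9,11(13)-trien-3-yl (2E,4E,6R)-4,6-dimethylocta-2,4-dienoate (CNP0160850.1) | C=C(COC(C)=O)[C@@]1(O)C[C@]2(C)C(=CC1=O)C=C[C@H](OC(=O)/C=C/C(C)=C/[C@H](C)CC)[C@H]2C | target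

**Step count and risks**

Total step count: 18. Longest linear sequence: 15 steps (steps 1–14, then step 18); the acid 27 is made in 3 steps (15–17).

Steps most likely to fail, riskiest first:

Step 2. What may go wrong: the carbenoid may deprotonate the hindered ketone instead of adding to it, or the CH2 carbon may migrate in place of the quaternary carbon, so that the new carbon is inserted on the wrong side of the carbonyl. The fallback sets out from 2 and returns at 7. Ring A is still grown from the five-membered ring, but by a diazoalkane homologation (Tiffeneau–Demjanov type), whose known preference is migration of the less substituted carbon. Compound 2 with (trimethylsilyl)diazomethane and BF3·OEt2 (CH2Cl2, −78 → −20 °C, then desilylation on silica) should give the six-ring ketone with its carbonyl at C4 next to the quaternary carbon, (5R)-8,8-(propane-1,3-diyldithio)-11,12,13,15-tetranoreremophil-9-en-4-one F1. MeMgBr with CeCl3 (THF, −78 °C) should then add the C15 methyl to give the tertiary alcohol 4-hydroxy-8,8-(propane-1,3-diyldithio)-11,12,13-trinoreremophil-9-ene F2. Dehydration with SOCl2 in pyridine (0 °C) towards the ring CH2 should give diene 7.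

Step 10. What may go wrong: proton transfer from acetone to the hindered enolate, and reversal of the congested aldol addition on warming. The fallback sets out from 14 and returns at 17. The same enolate (LiN(i-Pr)2, THF, −78 °C) is added to acetaldehyde, which is faster and far less reversible, to give the secondary aldol (3S,4S,5S,7S)-7-(1-hydroxyethyl)-3,7-bis(methoxymethoxy)-11,12,13-trinoreremophila-1,9-dien-8-one F6. Dess–Martin periodinane should oxidise it to the 7-acetyl compound (3S,4S,5S,7S)-7-acetyl-3,7-bis(methoxymethoxy)-11,12,13-trinoreremophila-1,9-dien-8-one F7. Ph3P=CH2 (THF, 0 °C) should methylenate the methyl ketone, the less hindered and non-conjugated of the two carbonyls, to give 17.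

Step 4. What may go wrong: loss of site selectivity between the two trisubstituted alkenes, and oxidation at sulfur during the peroxide work-up. The fallback sets out from 2 and returns at 9. Step 2 is run as far as enolate 5, which is protonated at −78 °C with 2,6-di-tert-butylphenol instead of being triflated; protonation at C4 anti to the angular methyl should give the 4,5-cis ketone (4S,5S)-8,8-(propane-1,3-diyldithio)-11,12,13-trinoreremophil-9-en-3-one F3. LiBH(s-Bu)3 (THF, −78 °C) should attack from the same open face and give the axial alcohol (3R,4S,5S)-8,8-(propane-1,3-diyldithio)-11,12,13-trinoreremophil-9-en-3-ol F4, with the hydroxyl cis to both methyls. Mitsunobu inversion (4-nitrobenzoic acid, PPh3, diisopropyl azodicarboxylate, THF) should give (3S,4S,5S)-8,8-(propane-1,3-diyldithio)-11,12,13-trinoreremophil-9-en-3-yl 4-nitrobenzoate F5, which has the required C3 configuration. K2CO3 in MeOH returns 9.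

Further compounds
F1 | step 2 | (5R)-8,8-(propane-1,3-diyldithio)-11,12,13,15-tetranoreremophil-9-en-4-one | C[C@@]12CCC3(SCCCS3)C=C1CCCC2=O
F2 | step 2 | 4-hydroxy-8,8-(propane-1,3-diyldithio)-11,12,13-trinoreremophil-9-ene (either C4 epimer) | C[C@@]12CCC3(SCCCS3)C=C1CCCC2(C)O
F3 | step 4 | (4S,5S)-8,8-(propane-1,3-diyldithio)-11,12,13-trinoreremophil-9-en-3-one | C1C[C@]2(C)C(=CC13SCCCS3)CCC(=O)[C@H]2C
F4 | step 4 | (3R,4S,5S)-8,8-(propane-1,3-diyldithio)-11,12,13-trinoreremophil-9-en-3-ol | C1C[C@]2(C)C(=CC13SCCCS3)CC[C@@H](O)[C@H]2C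
F5 | step 4 | (3S,4S,5S)-8,8-(propane-1,3-diyldithio)-11,12,13-trinoreremophil-9-en-3-yl 4-nitrobenzoate | C1C[C@]2(C)C(=CC13SCCCS3)CC[C@H](OC(=O)c3ccc(cc3)[N+](=O)[O-])[C@H]2C
F6 | step 10 | (3S,4S,5S,7S)-7-(1-hydroxyethyl)-3,7-bis(methoxymethoxy)-11,12,13-trinoreremophila-1,9-dien-8-one (either carbinol epimer) | CC(O)[C@@]1(OCOC)C[C@]2(C)C(=CC1=O)C=C[C@H](OCOC)[C@H]2C
F7 | step 10 | (3S,4S,5S,7S)-7-acetyl-3,7-bis(methoxymethoxy)-11,12,13-trinoreremophila-1,9-dien-8-one | CC(=O)[C@@]1(OCOC)C[C@]2(C)C(=CC1=O)C=C[C@H](OCOC)[C@H]2C
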